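**Retrosynthetic overview**

1. Rings: A = chalcone-bearing resorcinol on C3, B = prenylated benzoyl ring on C4, C = resorcinol on C5, D = far chalcone ring; cyclohexene carbons: C1 (C–CH3), C2 (=CH), C3, C4, C5, C6 (CH2).
2. 17 ⇐ 15: acid removes six MOM groups and opens a temporary O–C1 aryl ether bridge by β-silyl (Peterson-type) elimination, the silicon on C2 fixing the C1=C2 alkene; 15 ⇐ 14 by Claisen–Schmidt condensation (adds ring D).
3. 14 ⇐ enaminone 11 + 2,4-dihydroxyacetophenone 1 (ring A): C-arylation, ortho-quinone methide formation and a bridging intramolecular hetero-Diels–Alder reaction make ring A–C3, then C2–C3 (closes the carbocycle) and O–C1 (temporary pyran) in one operation.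
4. 11 ⇐ 10 ⇐ 9 (aminomethylenation, silylmethylenation); 9 ⇐ chalcone 7 + acetone (catalytic asymmetric Michael addition, sets C5); 7 ⇐ 4 + 6.
5. Enabling feature: C3 is bonded to the ring A carbon that lies between two phenolic C–OH carbons, so C3 can be the methide carbon of an ortho-quinone methide whose oxygen sits 1,3 to the methyl-bearing alkene carbon C1 across C2. Ring order: carbocycle and bridging pyran together (step 8), pyran reopened (step 10).

Key step: step 8

Abbreviations: MOM = methoxymethyl; ArB = 2,4-bis(methoxymethoxy)-3-(3-methylbut-2-en-1-yl)phenyl; ArC = 2,4-bis(methoxymethoxy)phenyl.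

Assumption: 10–13 are carried as E/Z mixtures at the silyl alkene and 14–15 as both epimers at the silicon-bearing bridge carbon; step 10 erases this element, so the SMILES leave it open.

**Step 1**
Reactants: 1 2,4-dihydroxyacetophenone; 2 prenyl bromide (1-bromo-3-methylbut-2-ene)
Product: 3 1-[2,4-dihydroxy-3-(3-methylbut-2-en-1-yl)phenyl]ethan-1-one
Conditions: KOH, H2O, 0 °C to rt
Reagents that add atoms: none
Why: Phenolate C-alkylation (C-prenylation) at the resorcinol carbon flanked by both oxygens, favoured over O-alkylation in water; the O- and C5-prenylated isomers should be separable by chromatography.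

**Step 2**
Reactants: 3 1-[2,4-dihydroxy-3-(3-methylbut-2-en-1-yl)phenyl]ethan-1-one
Product: 4 1-[2,4-bis(methoxymethoxy)-3-(3-methylbut-2-en-1-yl)phenyl]ethan-1-one (ArB–COCH3)
Conditions: NaH, MOMCl, DMF, 0 °C to rt
Reagents that add atoms: chloromethyl methyl ether, COCCl
Why: Williamson-type MOM ether formation on both phenoxides; irreversible deprotonation with NaH should also engage the hydrogen-bonded ortho hydroxyl.

**Step 3**
Reactants: 5 2,4-dihydroxybenzaldehyde
Product: 6 2,4-bis(methoxymethoxy)benzaldehyde (ArC–CHO)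
Conditions: NaH, MOMCl, DMF, 0 °C to rt
Reagents that add atoms: chloromethyl methyl ether, COCCl
Why: Same MOM protection as in step 2, giving a base-stable aldehyde that serves twice (rings C and D).

**Step 4**
Reactants: 4 ArB–COCH3; 6 ArC–CHO
Product: 7 (E)-1-ArB-3-ArC-prop-2-en-1-one
Conditions: KOH, EtOH/H2O, rt
Reagents that add atoms: none
Why: Claisen–Schmidt aldol condensation of a methyl ketone with a non-enolisable aldehyde, giving the thermodynamic E-chalcone.

**Step 5**
Reactants: 7 (E)-1-ArB-3-ArC-prop-2-en-1-one; 8 acetone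
Product: 9 (3S)-1-ArB-3-ArC-hexane-1,5-dione
Conditions: 1-(trans-2-aminocyclohexyl)-3-[3,5-bis(trifluoromethyl)phenyl]thiourea (20 mol %), PhCO2H (20 mol %), acetone, rt
Reagents that add atoms: none
Why: Enamine-mediated asymmetric Michael addition of acetone to the thiourea-bound chalcone, in which the catalyst backbone selects the enone face and so sets C5; the catalyst antipode that delivers the (3S) adduct is to be used.

**Step 6**
Reactants: 9 (3S)-1-ArB-3-ArC-hexane-1,5-dione
Product: 10 (3S)-1-ArB-3-ArC-5-methyl-6-(trimethylsilyl)hex-5-en-1-one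
Conditions: Cp2Ti(CH2SiMe3)2 (1.5 equiv), PhMe, 100 °C
Reagents that add atoms: bis(cyclopentadienyl)bis(trimethylsilylmethyl)titanium, C[Si](C)(C)[CH2-].C[Si](C)(C)[CH2-].c1cc[cH-]c1.c1cc[cH-]c1.[Ti+4]
Why: Carbonyl olefination by the thermally generated titanium alkylidene Cp2Ti=CHSiMe3 (titanocene alkylidene olefination); it is non-basic, so C5 and the enolisable positions are untouched, and the methyl ketone should react ahead of the hindered, electron-rich aryl ketone.

**Step 7**
Reactants: 10 (3S)-1-ArB-3-ArC-5-methyl-6-(trimethylsilyl)hex-5-en-1-one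
Product: 11 (3R)-1-ArB-3-ArC-2-[(dimethylamino)methylidene]-5-methyl-6-(trimethylsilyl)hex-5-en-1-one
Conditions: t-BuOCH(NMe2)2, PhMe, 110 °C
Reagents that add atoms: tert-butoxybis(dimethylamino)methane, CC(C)(C)OC(N(C)C)N(C)C
Why: Aminomethylenation (aminal ester condensation) of the only enolisable α-methylene gives the vinylogous amide and installs the future C3 at the aldehyde oxidation level; C5 is not touched (its descriptor changes only through the CIP priorities).

**Step 8**
Reactants: 11 (3R)-1-ArB-3-ArC-2-[(dimethylamino)methylidene]-5-methyl-6-(trimethylsilyl)hex-5-en-1-one; 1 2,4-dihydroxyacetophenone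
Product: 14 1-[(2S,4S,5R,6S)-5-(ArB-carbonyl)-4-ArC-7-hydroxy-2-methyl-11-(trimethylsilyl)-3,4,5,6-tetrahydro-2H-2,6-methano-1-benzoxocin-8-yl]ethan-1-one, via 2-hydroxyaryl enone 12 (not isolated), via ortho-quinone methide 13 (not isolated)
Conditions: AcOH (1.5 equiv), PhMe, 80 °C, then 130 °C (sealed tube)
Reagents that add atoms: none
Why: Proposed new method: acid-assisted addition–elimination of the resorcinol carbon of 1 that lies between the two hydroxyls onto the protonated enaminone should expel dimethylamine and give the 2-hydroxyaryl enone 12, which the dimethylammonium acetate formed in the flask should tautomerise (proton from the para hydroxyl to the enone α-carbon C4) to the ortho-quinone methide 13, and 13 should be trapped irreversibly by the tethered vinylsilane in an inverse-electron-demand hetero-Diels–Alder reaction that forms C2–C3 and O–C1. The closest known reaction type is the amine- or acid-mediated domino phenol–aldehyde condensation, ortho-quinone methide formation and intramolecular hetero-Diels–Alder reaction that gives hexahydrocannabinol-type tricycles from citronellal and resorcinols, here proposed in the bridging mode with a vinylsilane and a 2-acyl enaminone. The carbocycle closes through the C2–C3 bond with both alkene carbons inside the new ring (6-endo with respect to the alkene), and the temporary dihydropyran closes through the O–C1 bond of the same cycloaddition, giving an oxabicyclo[3.3.1]nonane. C3 is controlled by the bridge, which forces ring A axial on the chair carbocycle, together with the existing C5 centre, whose aryl group must stay equatorial because an axial one would collide with the aryl–oxygen bridge, so rings A and C end up trans; C4 is epimerisable under the conditions (through 12/13 and by enolisation of 14) and should settle with the aroyl group equatorial in the locked bicycle, that is cis to ring A and trans to ring C; C1 follows from the suprafacial addition, and the silicon-bearing carbon follows the alkene geometry and is lost later. The step needs attack at the resorcinol carbon between the hydroxyls (the usual site for iminium and aldehyde electrophiles on 2,4-dihydroxyaryl ketones; bridging through either phenolic oxygen converges on 17), the vinylsilane and not the prenyl alkene as the 2π partner (only it reaches C3 through a six-membered transition state with oxygen bonding to the tertiary carbon), and survival of the β-silyl ether, which the weakly acidic buffered medium should secure.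

**Step 9**
Reactants: 14 bridged acetyl ketone; 6 ArC–CHO
Product: 15 (E)-3-ArC-1-[(2S,4S,5R,6S)-5-(ArB-carbonyl)-4-ArC-7-hydroxy-2-methyl-11-(trimethylsilyl)-3,4,5,6-tetrahydro-2H-2,6-methano-1-benzoxocin-8-yl]prop-2-en-1-one
Conditions: KOH, EtOH/H2O, rt
Reagents that add atoms: none
Why: Claisen–Schmidt condensation of the ring A methyl ketone builds the chalcone arm; the β-silyl ether and MOM groups are base-stable, and any enolisation at C4 returns the equatorial aroyl group in the locked bicycle.

**Step 10**
Reactants: 15 bridged chalcone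
Product: 17 kuwanon J, via hexakis-MOM ether 16 (not isolated)
Conditions: 3 M HCl, MeOH, 0 °C to rt
Reagents that add atoms: none
Why: Acid ionises the tertiary β-silyl aryl ether and the β-silyl cation loses silicon (Peterson-type β-elimination), which places the double bond at C1=C2 only and frees the ring A phenol; methanolysis of the six MOM acetals follows, and no stereocentre is involved provided the exposure is short enough to avoid enolisation at C4.

**Compound list**

1 | 2,4-dihydroxyacetophenone | CC(=O)c1ccc(O)cc1O | starting material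
2 | prenyl bromide (1-bromo-3-methylbut-2-ene) | CC(C)=CCBr | starting material
3 | 1-[2,4-dihydroxy-3-(3-methylbut-2-en-1-yl)phenyl]ethan-1-one | CC(=O)c1ccc(O)c(CC=C(C)C)c1O | intermediate
4 | 1-[2,4-bis(methoxymethoxy)-3-(3-methylbut-2-en-1-yl)phenyl]ethan-1-one | CC(=O)c1ccc(OCOC)c(CC=C(C)C)c1OCOC | intermediate
5 | 2,4-dihydroxybenzaldehyde | O=Cc1ccc(O)cc1O | starting material
6 | 2,4-bis(methoxymethoxy)benzaldehyde | O=Cc1ccc(OCOC)cc1OCOC | intermediate
7 | (E)-1-ArB-3-ArC-prop-2-en-1-one | COCOc1ccc(/C=C/C(=O)c2ccc(OCOC)c(CC=C(C)C)c2OCOC)c(OCOC)c1 | intermediate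
8 | acetone | CC(C)=O | starting material
9 | (3S)-1-ArB-3-ArC-hexane-1,5-dione | CC(=O)C[C@@H](CC(=O)c1ccc(OCOC)c(CC=C(C)C)c1OCOC)c1ccc(OCOC)cc1OCOC | intermediate
10 | (3S)-1-ArB-3-ArC-5-methyl-6-(trimethylsilyl)hex-5-en-1-one (E/Z mixture) | C[Si](C)(C)C=C(C)C[C@@H](CC(=O)c1ccc(OCOC)c(CC=C(C)C)c1OCOC)c1ccc(OCOC)cc1OCOC | intermediate
11 | (3R)-1-ArB-3-ArC-2-[(dimethylamino)methylidene]-5-methyl-6-(trimethylsilyl)hex-5-en-1-one (same spatial arrangement at C-3 as in 10) | CN(C)C=C(C(=O)c1ccc(OCOC)c(CC=C(C)C)c1OCOC)[C@H](CC(C)=C[Si](C)(C)C)c1ccc(OCOC)cc1OCOC | intermediate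
12 | (3R)-2-[(3-acetyl-2,6-dihydroxyphenyl)methylidene]-1-ArB-3-ArC-5-methyl-6-(trimethylsilyl)hex-5-en-1-one | CC(=O)c1ccc(O)c(C=C(C(=O)c2ccc(OCOC)c(CC=C(C)C)c2OCOC)[C@H](CC(C)=C[Si](C)(C)C)c2ccc(OCOC)cc2OCOC)c1O | intermediate
13 | ortho-quinone methide tautomer of 12 (4-acetyl-3-hydroxy-2-ylidene-cyclohexa-3,5-dien-1-one; the carbon next to the methide is sp3, and it and the ArC-bearing carbon are configured as in 14) | CC(=O)C1=C(O)C(=C[C@H](C(=O)c2ccc(OCOC)c(CC=C(C)C)c2OCOC)[C@H](CC(C)=C[Si](C)(C)C)c2ccc(OCOC)cc2OCOC)C(=O)C=C1 | intermediate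
14 | 1-[(2S,4S,5R,6S)-5-(ArB-carbonyl)-4-ArC-7-hydroxy-2-methyl-11-(trimethylsilyl)-3,4,5,6-tetrahydro-2H-2,6-methano-1-benzoxocin-8-yl]ethan-1-one (both C-11 epimers) | CC(=O)c1ccc2O[C@@]3(C)C[C@H](c4ccc(OCOC)cc4OCOC)[C@@H](C(=O)c4ccc(OCOC)c(CC=C(C)C)c4OCOC)[C@@H](c2c1O)C3[Si](C)(C)C | intermediate
15 | (E)-3-ArC-1-[(2S,4S,5R,6S)-5-(ArB-carbonyl)-4-ArC-7-hydroxy-2-methyl-11-(trimethylsilyl)-3,4,5,6-tetrahydro-2H-2,6-methano-1-benzoxocin-8-yl]prop-2-en-1-one (both C-11 epimers) | COCOc1ccc(/C=C/C(=O)c2ccc3O[C@@]4(C)C[C@H](c5ccc(OCOC)cc5OCOC)[C@@H](C(=O)c5ccc(OCOC)c(CC=C(C)C)c5OCOC)[C@@H](c3c2O)C4[Si](C)(C)C)c(OCOC)c1 | intermediate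
16 | (E)-3-ArC-1-[3-[(1S,5S,6R)-6-(ArB-carbonyl)-5-ArC-3-methylcyclohex-2-en-1-yl]-2,4-dihydroxyphenyl]prop-2-en-1-one (kuwanon J with rings B, C and D as MOM ethers) | CC(C)=CCc1c(OCOC)ccc(C(=O)[C@H]2[C@@H](c3c(O)ccc(C(=O)/C=C/c4ccc(OCOC)cc4OCOC)c3O)C=C(C)C[C@@H]2c2ccc(OCOC)cc2OCOC)c1OCOC | intermediate
17 | kuwanon J, (E)-1-[3-[(1S,5S,6R)-6-[2,4-dihydroxy-3-(3-methylbut-2-en-1-yl)benzoyl]-5-(2,4-dihydroxyphenyl)-3-methylcyclohex-2-en-1-yl]-2,4-dihydroxyphenyl]-3-(2,4-dihydroxyphenyl)prop-2-en-1-one | CC(C)=CCc1c(O)ccc(C(=O)[C@H]2[C@@H](c3c(O)ccc(C(=O)/C=C/c4ccc(O)cc4O)c3O)C=C(C)C[C@@H]2c2ccc(O)cc2O)c1O | target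

**Step count and risks**

Total steps: 10. Longest linear sequence: 9 steps (1 → 3 → 4 → 7 → 9 → 10 → 11 → 14 → 15 → 17).

Steps most likely to fail:

Step 8 (Proposed new method). The quinone methide may not be intercepted. The enone 12 could rest as its cyclic hemiketal or benzopyrylium form, the quinone methide could revert faster than it cycloadds, or the resorcinol could be attacked at the wrong carbon. Fallback with known chemistry: set out from 11 and 1, stop the C-arylation at 60 °C (AcOH, PhMe) and isolate 12. Close the same C2–C3 bond by a Lewis acid-promoted vinylsilane-terminated conjugate cyclisation (intramolecular Sakurai-type; Me2AlCl, CH2Cl2, −78 °C), in which silicon is lost directly, to give 1-[3-[(1S,5S,6R)-6-(ArB-carbonyl)-5-ArC-3-methylcyclohex-2-en-1-yl]-2,4-dihydroxyphenyl]ethan-1-one F1. Here ring A and ring C should end up trans through the chair transition state with the C5 aryl equatorial, and C4 would be adjusted by equilibration with DBU and separation of epimers. Claisen–Schmidt condensation of F1 with 6 (KOH, EtOH) returns to the route at 16.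

Step 10. Under protic acid the prenyl group may cyclise onto its neighbouring phenol, the ring A phenol may add back to the new alkene, and C4 may epimerise by enolisation. Fallback: set out from 15 and split the operation into two aprotic reactions of different type. First the Lewis acid-induced Peterson-type fragmentation (BF3·OEt2, 2,6-di-tert-butylpyridine, CH2Cl2, −78 °C) gives 16 as an isolated compound. Then the MOM groups are transferred to a thiol (ZnBr2, n-PrSH, CH2Cl2, 0 °C) to reach 17. This fallback makes no new compound (none F0).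

Step 5. The enamine addition to the electron-rich, ortho-substituted chalcone may be slow or poorly face-selective. Fallback: set out from 7 and add allyl acetoacetate in a Michael reaction under a cinchona-derived bifunctional thiourea catalyst, giving allyl (3R)-2-acetyl-5-ArB-3-ArC-5-oxopentanoate F2 (C-2 epimers, same spatial arrangement at the aryl-bearing carbon as in 9). Deallylative decarboxylation (Pd(OAc)2, PPh3, HCO2H, Et3N, THF, rt; zerovalent palladium formed in the flask) returns to the route at 9.

**Further compounds**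

F1 | step 8 | 1-[3-[(1S,5S,6R)-6-(ArB-carbonyl)-5-ArC-3-methylcyclohex-2-en-1-yl]-2,4-dihydroxyphenyl]ethan-1-one | CC(C)=CCc1c(OCOC)ccc(C(=O)[C@H]2[C@@H](c3c(O)ccc(C(C)=O)c3O)C=C(C)C[C@@H]2c2ccc(OCOC)cc2OCOC)c1OCOC
F0 | step 10 | none | none
F2 | step 5 | allyl (3R)-2-acetyl-5-ArB-3-ArC-5-oxopentanoate (C-2 epimers) | CC(=O)C(C(=O)OCC=C)[C@@H](CC(=O)c1ccc(OCOC)c(CC=C(C)C)c1OCOC)c1ccc(OCOC)cc1OCOC
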